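**Plan**
- Retrosynthesis: the two benzyl ethers and both benzoate C–O bonds go first. The C7–OH and C3–OH are then traced to one O3–SiMe2–C7 bridge (Tamao–Fleming), the C1–C7 bond is cut (key step), and last the ring C–C bond between former C1 and C6 of D-glucose (Ferrier carbocyclisation).
- Forward: diacetone-D-glucose gives a hex-5-enopyranoside, then the cyclohexanone ring, then the enone. A silicon tether on O3 closes a temporary oxasilinane ring onto C1, the bridge is oxidised off, and benzoylation and debenzylation finish the route.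
- Enabling feature: O3 on C3 and the exocyclic C7 on C1 are 1,3-cis on the cyclohexene ring and are exactly the two benzoylated oxygens. An O3–Si–C7 bridge (a 2-oxa-3-silabicyclo[3.3.1]nonene) can therefore deliver C7 to C1 and later release both hydroxyls.
- Stereochemistry: C2, C3 and C4 are C4, C3 and C2 of D-glucose and are never touched; C1 is set by the tether, which reaches the carbonyl only from the face of O3.

Key step: step 10

Assumption: the Fischer glycosidation in step 2 is expected to favour the α-pyranoside, which is drawn and carried on. The β-anomer would serve equally, since the anomeric substituent is lost in step 5. Carbocycle atoms carry the target numbering (C1 carbinol carbon, C7 exocyclic carbon); the α face is the face of O3.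

**Route**

Step 1
Reactants: 1 diacetone-D-glucose; 2 2-(bromomethyl)naphthalene
Product: 3 1,2:5,6-di-O-isopropylidene-3-O-(2-naphthylmethyl)-α-D-glucofuranose
Conditions: NaH, n-Bu4NI (cat.), THF/DMF, 0 °C to rt
Reagents that add atoms: 2-(bromomethyl)naphthalene (2), BrCc1ccc2ccccc2c1
Why: Williamson etherification of the only free hydroxyl (O3) with an activated benzylic bromide; no stereocentre is touched.

Step 2
Reactants: 3
Product: 4 methyl 3-O-(2-naphthylmethyl)-α-D-glucopyranoside
Conditions: HCl (0.5 M) in MeOH, 65 °C; NaHCO3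
Reagents that add atoms: methanol, CO
Why: Acid-catalysed methanolysis removes both acetonides and Fischer glycosidation equilibrates the sugar to the methyl pyranoside (α favoured by the anomeric effect), while the naphthylmethyl ether should tolerate dilute methanolic acid as a benzyl ether does.

Step 3
Reactants: 4
Product: 5 methyl 6-deoxy-6-iodo-3-O-(2-naphthylmethyl)-α-D-glucopyranoside
Conditions: I2, PPh3, imidazole, THF, 65 °C
Reagents that add atoms: iodine, II
Why: Garegg (Appel-type) iodination through the alkoxyphosphonium salt is selective for the primary C6 hydroxyl over the two secondary ones.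

Step 4
Reactants: 5; 6 benzyl bromide
Product: 8 methyl 2,4-di-O-benzyl-6-deoxy-3-O-(2-naphthylmethyl)-α-D-xylo-hex-5-enopyranoside, via dibenzylated 6-iodide 7 (not isolated)
Conditions: NaH (excess), BnBr, DMF, 0 °C to rt; MeOH quench
Reagents that add atoms: benzyl bromide (6), BrCc1ccccc1
Why: Williamson benzylation of O2 and O4 and E2 dehydroiodination across C5–C6 by excess NaH in DMF run in one pot, a known entry to benzylated hex-5-enopyranosides; the O3 ether blocks 3,6-anhydro formation.

Step 5
Reactants: 8
Product: 9 (2S,3R,4S,5S)-2,4-bis(benzyloxy)-5-hydroxy-3-(2-naphthylmethoxy)cyclohexan-1-one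
Conditions: PdCl2 (0.1 equiv), dioxane/H2O (2:1), 60 °C
Reagents that add atoms: water, O
Why: Ferrier carbocyclisation: hydroxypalladation of the enol ether, loss of methanol to a C6-metalated 5-keto aldehyde and intramolecular aldol closure give the cyclohexanone; the new carbinol should form mainly trans to the O3 substituent, and its configuration is erased in step 6.

Step 6
Reactants: 9
Product: 11 (4S,5R,6S)-4,6-bis(benzyloxy)-5-(2-naphthylmethoxy)cyclohex-2-en-1-one, via mesylate 10 (not isolated)
Conditions: MsCl, Et3N, DCM, 0 °C to rt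
Reagents that add atoms: none
Why: Mesylation of the β-hydroxy ketone followed by E1cB elimination gives the conjugated enone, the sulfonate leaving in preference to the β-alkoxy group on the other side of the carbonyl.

Step 7
Reactants: 11
Product: 12 (4S,5R,6S)-4,6-bis(benzyloxy)-5-hydroxycyclohex-2-en-1-one
Conditions: DDQ, DCM/pH 7 phosphate buffer (10:1), 0 °C to rt
Reagents that add atoms: none
Why: Oxidative naphthylmethyl ether cleavage: DDQ abstracts hydride from the electron-rich naphthylmethyl group and water hydrolyses the oxocarbenium ion, while benzyl ethers and the electron-poor enone should be untouched.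

Step 8
Reactants: 12; 13 (bromomethyl)chlorodimethylsilane
Product: 14 (4S,5R,6S)-4,6-bis(benzyloxy)-5-{[(bromomethyl)dimethylsilyl]oxy}cyclohex-2-en-1-one
Conditions: BrCH2SiMe2Cl, imidazole, DCM, 0 °C
Reagents that add atoms: (bromomethyl)chlorodimethylsilane (13), C[Si](C)(Cl)CBr
Why: Silylation of the secondary hydroxyl (O3 of the target) with a small chlorosilane, as in the preparation of Stork–Nishiyama tethers; the mild base spares the elimination-prone enone.

Step 9
Reactants: 14
Product: 15 (4S,5R,6S)-4,6-bis(benzyloxy)-5-{[(iodomethyl)dimethylsilyl]oxy}cyclohex-2-en-1-one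
Conditions: NaI, acetone, rt to 40 °C, dark
Reagents that add atoms: NaI, [Na+].[I-]
Why: Finkelstein exchange (SN2 at the primary α-silyl carbon, driven by precipitation of NaBr) supplies the iodide needed for fast halogen–lithium exchange.

Step 10
Reactants: 15
Product: 17 bridged siloxane tertiary alcohol (O3–SiMe2–C7 bridge from C3 to C1 on the α face; C1–OH β; 2,4-di-O-benzyl), via lithiomethylsilyl ether 16 (not isolated)
Conditions: LaCl3·2LiCl (1.1 equiv), THF/Et2O, 0 °C then −100 °C; t-BuLi (2.1 equiv, pentane), −100 °C, 10 min; aq NH4Cl at −100 °C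
Reagents that add atoms: none
Why: Proposed new method: t-BuLi should undergo iodine–lithium exchange at the primary α-silyl iodide faster than it adds to the carbonyl, and the silylmethyl carbanion 16 then adds 1,2 to C1 to form C1–C7; the closest known reactions are exchange-initiated cyclisations of iodo ketones (intramolecular Barbier or Parham type) and the intermolecular hydroxymethylation of ketones and enones with (alkoxydimethylsilyl)methyl Grignard reagents. The 1-oxa-2-silacyclohexane ring (C1, C7, Si, O3, C3, C2) closes 6-exo-trig on the carbonyl carbon and gives a 2-oxa-3-silabicyclo[3.3.1]non-6-ene. The C1 stereocentre is set by the tether: the three-atom O3–Si–C7 chain can span C3 and C1 only 1,3-diaxially on the face of O3, reached through the half-chair with O3 axial, so C7 enters cis to O3 and the hydroxyl ends cis to the C2 benzyloxy group. The step needs 1,2- over 1,4-addition (C5 is also 1,3 to C3) and addition over enolisation at C2 with β-loss of the O3 silanolate; the hard, localised α-silyl anion and the oxophilic lanthanum salt, which activates the carbonyl and tempers basicity, should secure both. The metal alkoxide of the β-silyl carbinol is quenched cold, before Peterson elimination can set in.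

Step 11
Reactants: 17
Product: 18 (1S,2S,3R,4S)-2,4-bis(benzyloxy)-1-(hydroxymethyl)cyclohex-5-ene-1,3-diol
Conditions: H2O2 (30% aq), KF, KHCO3, THF/MeOH (1:1), rt
Reagents that add atoms: hydrogen peroxide, OO
Why: Tamao–Fleming oxidation: fluoride-activated silicon takes up hydroperoxide and C7 migrates from Si to O, while the Si–O3 bond is hydrolysed, so the primary C7–OH and secondary C3–OH are released together, as for the β-hydroxy(alkoxy)silanes of nucleophilic hydroxymethylation.

Step 12
Reactants: 18; 19 benzoyl chloride
Product: 20 (1S,2S,3R,4S)-3-benzoyloxy-1-(benzoyloxymethyl)-2,4-bis(benzyloxy)cyclohex-5-en-1-ol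
Conditions: BzCl (2.3 equiv), pyridine, DMAP (cat.), DCM, 0 °C to rt
Reagents that add atoms: benzoyl chloride (19), O=C(Cl)c1ccccc1
Why: Nucleophile-catalysed acylation esterifies the primary C7 and secondary C3 hydroxyls, while the tertiary C1 hydroxyl is too hindered to react under these conditions.

Step 13
Reactants: 20
Product: 21 (1S,2S,3R,4S)-3-benzoyloxy-1-(benzoyloxymethyl)cyclohex-5-ene-1,2,4-triol (target)
Conditions: BCl3 (1 M in DCM), C6HMe5, DCM, −78 °C; MeOH quench
Reagents that add atoms: none
Why: Lewis-acid debenzylation: BCl3 coordinates the ether oxygens and the benzyl cation is trapped by pentamethylbenzene; at −78 °C benzoates and the alkene should be inert, and ionisation of the tertiary allylic C1–O bond is disfavoured by its electron-withdrawing oxygen neighbours.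

**Compound list**
1 | diacetone-D-glucose (1,2:5,6-di-O-isopropylidene-α-D-glucofuranose) | CC1(C)OC[C@@H](O1)[C@H]1O[C@@H]2OC(C)(C)O[C@@H]2[C@H]1O | starting material
2 | 2-(bromomethyl)naphthalene | BrCc1ccc2ccccc2c1 | starting material
3 | 1,2:5,6-di-O-isopropylidene-3-O-(2-naphthylmethyl)-α-D-glucofuranose | CC1(C)OC[C@@H](O1)[C@H]1O[C@@H]2OC(C)(C)O[C@@H]2[C@H]1OCc1ccc2ccccc2c1 | intermediate
4 | methyl 3-O-(2-naphthylmethyl)-α-D-glucopyranoside | CO[C@H]1O[C@H](CO)[C@@H](O)[C@H](OCc2ccc3ccccc3c2)[C@H]1O | intermediate
5 | methyl 6-deoxy-6-iodo-3-O-(2-naphthylmethyl)-α-D-glucopyranoside | CO[C@H]1O[C@H](CI)[C@@H](O)[C@H](OCc2ccc3ccccc3c2)[C@H]1O | intermediate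
6 | benzyl bromide | BrCc1ccccc1 | starting material
7 | methyl 2,4-di-O-benzyl-6-deoxy-6-iodo-3-O-(2-naphthylmethyl)-α-D-glucopyranoside | CO[C@H]1O[C@H](CI)[C@@H](OCc2ccccc2)[C@H](OCc2ccc3ccccc3c2)[C@H]1OCc1ccccc1 | intermediate (not isolated)
8 | methyl 2,4-di-O-benzyl-6-deoxy-3-O-(2-naphthylmethyl)-α-D-xylo-hex-5-enopyranoside | CO[C@H]1OC(=C)[C@@H](OCc2ccccc2)[C@H](OCc2ccc3ccccc3c2)[C@H]1OCc1ccccc1 | intermediate
9 | (2S,3R,4S,5S)-2,4-bis(benzyloxy)-5-hydroxy-3-(2-naphthylmethoxy)cyclohexan-1-one | O=C1C[C@H](O)[C@H](OCc2ccccc2)[C@@H](OCc2ccc3ccccc3c2)[C@@H]1OCc1ccccc1 | intermediate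
10 | 5-O-mesylate of 9 | O=C1C[C@H](OS(C)(=O)=O)[C@H](OCc2ccccc2)[C@@H](OCc2ccc3ccccc3c2)[C@@H]1OCc1ccccc1 | intermediate (not isolated)
11 | (4S,5R,6S)-4,6-bis(benzyloxy)-5-(2-naphthylmethoxy)cyclohex-2-en-1-one | O=C1C=C[C@H](OCc2ccccc2)[C@@H](OCc2ccc3ccccc3c2)[C@@H]1OCc1ccccc1 | intermediate
12 | (4S,5R,6S)-4,6-bis(benzyloxy)-5-hydroxycyclohex-2-en-1-one | O=C1C=C[C@H](OCc2ccccc2)[C@@H](O)[C@@H]1OCc1ccccc1 | intermediate
13 | (bromomethyl)chlorodimethylsilane | C[Si](C)(Cl)CBr | starting material
14 | (4S,5R,6S)-4,6-bis(benzyloxy)-5-{[(bromomethyl)dimethylsilyl]oxy}cyclohex-2-en-1-one | O=C1C=C[C@H](OCc2ccccc2)[C@@H](O[Si](C)(C)CBr)[C@@H]1OCc1ccccc1 | intermediate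
15 | (4S,5R,6S)-4,6-bis(benzyloxy)-5-{[(iodomethyl)dimethylsilyl]oxy}cyclohex-2-en-1-one (key-step precursor) | O=C1C=C[C@H](OCc2ccccc2)[C@@H](O[Si](C)(C)CI)[C@@H]1OCc1ccccc1 | intermediate
16 | (lithiomethyl)dimethylsilyl ether of 12 | O=C1C=C[C@H](OCc2ccccc2)[C@@H](O[Si](C)(C)C[Li])[C@@H]1OCc1ccccc1 | intermediate (not isolated)
17 | 8,9-bis(benzyloxy)-3,3-dimethyl-2-oxa-3-silabicyclo[3.3.1]non-6-en-5-ol, bridge on the face of O3, hydroxyl cis to the C2 benzyloxy group (key-step product) | O[C@@]12C=C[C@H](OCc3ccccc3)[C@@H](O[Si](C)(C)C1)[C@@H]2OCc1ccccc1 | intermediate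
18 | (1S,2S,3R,4S)-2,4-bis(benzyloxy)-1-(hydroxymethyl)cyclohex-5-ene-1,3-diol | OC[C@@]1(O)C=C[C@H](OCc2ccccc2)[C@@H](O)[C@@H]1OCc1ccccc1 | intermediate
19 | benzoyl chloride | O=C(Cl)c1ccccc1 | starting material
20 | (1S,2S,3R,4S)-3-benzoyloxy-1-(benzoyloxymethyl)-2,4-bis(benzyloxy)cyclohex-5-en-1-ol | O=C(OC[C@@]1(O)C=C[C@H](OCc2ccccc2)[C@@H](OC(=O)c2ccccc2)[C@@H]1OCc1ccccc1)c1ccccc1 | intermediate
21 | 1α-benzoyloxymethyl-3α-benzoyloxycyclohex-5-ene-1β,2β,4β-triol, (1S,2S,3R,4S) | O=C(OC[C@@]1(O)C=C[C@H](O)[C@@H](OC(=O)c2ccccc2)[C@@H]1O)c1ccccc1 | target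

**Step count**
Total steps: 13. Longest linear sequence: 13 steps, from 1.

**Steps most likely to fail**

1. Step 10 (proposed new method). Possible failures are direct transfer of the tert-butyl group to the activated carbonyl before exchange, enolisation at C2 with β-loss of the silanolate, and conjugate delivery to C5. Fallback with known chemistry, from enone 11 to triol 18: (isopropoxydimethylsilyl)methylmagnesium chloride (from (chloromethyl)isopropoxydimethylsilane and Mg) with anhydrous CeCl3 in THF at −78 °C should add 1,2 to give the tertiary β-hydroxysilane F1. Equatorial attack of the bulky reagent, cis to O3 and trans to the C2 benzyloxy group, is expected, but the face is now substrate-controlled and not enforced. Tamao–Fleming oxidation (H2O2, KF, KHCO3) gives the 1,7-diol F2, and DDQ removal of the naphthylmethyl ether returns to 18.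

2. Step 13. Possible failures are ionisation of the tertiary allylic carbinol under the Lewis acid, benzoate migration through an acyloxonium ion, and incomplete cleavage of the hindered ethers. Fallback, from 20 to 21: replace Lewis-acid heterolysis by neutral photo-oxidative debenzylation (DDQ, 525 nm irradiation, wet DCM). Single-electron oxidation of the benzyl arene leads to a hemiacetal that hydrolyses to the alcohol and benzaldehyde, and alkenes and esters are tolerated. This fallback makes no new compound (F0).

3. Step 4. Possible failures are incomplete dehydroiodination, intermolecular alkoxide displacement of the iodide, and base-induced degradation during the one-pot double alkylation and elimination. Fallback, from 5 to 8: decouple the two events. Acid-catalysed benzylation with benzyl 2,2,2-trichloroacetimidate and TfOH (cat.) gives 7 as an isolated compound, and AgF in pyridine then effects the dehydroiodination to 8. This fallback makes no new compound (F0).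

**Further compounds**
F1 | step 10 | (1R,2S,3R,4S)-2,4-bis(benzyloxy)-1-{[isopropoxy(dimethyl)silyl]methyl}-3-(2-naphthylmethoxy)cyclohex-5-en-1-ol | CC(C)O[Si](C)(C)C[C@@]1(O)C=C[C@H](OCc2ccccc2)[C@@H](OCc2ccc3ccccc3c2)[C@@H]1OCc1ccccc1
F2 | step 10 | (1S,2S,3R,4S)-2,4-bis(benzyloxy)-1-(hydroxymethyl)-3-(2-naphthylmethoxy)cyclohex-5-en-1-ol | OC[C@@]1(O)C=C[C@H](OCc2ccccc2)[C@@H](OCc2ccc3ccccc3c2)[C@@H]1OCc1ccccc1
F0 | step 13 | none | none
F0 | step 4 | none | none
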